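Thursday's and Monday's runs differ in one charge, second substrate, at 0.250 and 0.375 of the starting-material charge. At 80.0 min their target stood at 7.6% and 7.2% of the starting material charged.

| flask | starting material | second substrate | solid reagent | remark | time |
|---|---|---|---|---|---|
| Thursday's | 20 mM | 5 mM | 40 mM | run made earlier |  |
| Monday's | 20 mM | 7.5 mM | 40 mM | run made earlier |  |
| Sunday's | 20 mM | 10 mM | 20 mM | run made earlier |  |
| flask | 20 mM | 10.0 mM | 40.0 mM |  | 80 min |

| run | time / min | target / % | starting material / % |
|---|---|---|---|
| Thursday's | 5.00 | 0.3 | 99.2 |
| Thursday's | 15.0 | 1.5 | 95.3 |
| Thursday's | 30.0 | 1.8 | 92.9 |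
| Thursday's | 40.0 | 4.2 | 89.5 |
| Thursday's | 60.0 | 6.1 | 85.1 |
| Thursday's | 80.0 | 7.6 | 80.7 |
| Monday's | 12.0 | 0.3 | 96.1 |
| Monday's | 25.0 | 2.1 | 91.7 |
| Monday's | 40.0 | 3.7 | 87.4 |
| Monday's | 50.0 | 5.3 | 84.7 |
| Monday's | 60.0 | 5.2 | 81.9 |
| Monday's | 80.0 | 7.2 | 77.4 |
| Sunday's | 6.00 | 0.2 | 97.4 |
| Sunday's | 12.0 | 1.2 | 94.1 |
| Sunday's | 25.0 | 1.5 | 89.6 |
| Sunday's | 40.0 | 3.7 | 83.7 |
| Sunday's | 80.0 | 5.5 | 72.8 |

(each reading ± 0.5 percentage points)

- solid, in amounts per volume of the solution: solid reagent
- at the start none of the solid reagent is in solution
- coupling partner is what solid reagent becomes in solution

* the target standing at 80 min, as a percentage of the starting material charged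
* concentration of coupling partner in solution at 40 min, in percent of saturation
* the change that raises the amount of target at 80 min, in percent of the starting material charged most ("none" if none brings more than 2 percentage points) (west / south-east / none)
* amount of target at 80 min, in percent of the starting material charged, after south-east

- west: doubling the solubility of the solid reagent, all else as stated
- south-east: doubling the dissolution coefficient of the solid reagent, all else as stated

Two views of the flask stand against each other, and the first is mine. Thursday's and Monday's runs give −0.133 for the second-substrate order, an apparent reaction order: the logarithm of the ratio of two target readings at one time, divided by the logarithm of the ratio of their second-substrate charges, other charges equal. It is a reading, since the two targets differ by 0.4 percentage points against a scatter of 0.5 points. The flask has the solid charge of those runs and second substrate at 0.500 of the starting-material charge, so carrying the order on from Monday's reading gives me 6.93% target.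

The second view, the forecast's, is about supply. Sunday's run had the flask's second substrate and half its solid, and it reached 5.5% target, which the forecast reads as “coupling partner supply being at least partly limiting”. It gives 9% target, coupling partner at 35% of saturation at 40 min, west as the best change, and 12.5% target after south-east.

The simulated flask gives 6.55% target, 0.38 points below my number and 2.4 points below the forecast's, so mine lies nearer. Coupling partner stands at 15.9% of saturation at 40 min. On the two changes to dissolving the forecast's choice stands: west adds 6.7 points against 4.9 points for south-east, and south-east brings the target to 11.4%.

    starting material + coupling partner → target (k = 3.60 M⁻¹ min⁻¹)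
    second substrate + coupling partner → second product (k = 9.70 M⁻¹ min⁻¹)
    starting material + second substrate → cross product (k = 0.420 M⁻¹ min⁻¹)
    solid reagent ⇌ coupling partner, rate k4*(cs4 - [coupling partner]) while solid is left; crystals form when [coupling partner] > cs4 (solubility = 1.80 mM, k = 0.0250 min⁻¹)

From Monday's reading to the flask's result the order comes out as −0.331, lower than the −0.133 read beforehand. The neighbouring flask holds 40 mM of second substrate, 2.00 times the starting-material charge, with everything else as in the flask. The same reckoning from Monday's reading gives it 5.76% target, but it stands at 1.95%, and the order from the flask to this neighbour is −0.875. Of the starting material charged, this neighbour keeps 34% and holds 63.6% as cross product.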